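**Plan**
- Retrosynthesis first returns the C7 benzoate and the C2/C3 acetates to ethers, then opens the C6–O bond of the oxirane to a trans-1,6-diol (the oxirane oxygen stays on C1).
- C1 (quaternary oxirane carbon carrying C7) and C6 (oxirane CH) are adjacent oxygen-bearing ring carbons, i.e. a masked α-ketol. The ring bond C1–C6 is therefore cut between a C1 ketone and a C6 aldehyde, which opens the only carbocycle.
- The acyclic L-ido keto-aldehyde (C6–C5–C4–C3–C2–C1–C7) is cut at C2–C1 into a glucose-derived xylo-pentodialdofuranose (C6–C2) and a 2-metallated allyl ether (C1, C7). The C=CH2 of that ether is the latent ketone and a vinyl group is the latent aldehyde.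
- Forward: the chain is joined by alkenyllithium addition; protecting groups are set (Bn on O4/O5, 2-naphthylmethyl on O2/O3/O7); the furanose is opened by methylenation; both alkenes are cleaved; the cyclohexane closes by carbene-catalysed benzoin; the oxirane closes; esters come last.
- Stereochemistry: C3, C4, C5 come from C4, C3, C2 of D-glucose; C2 from chelation-controlled addition (L-ido); C1 from the chair of the benzoin closure; C6 from hydroxyl-directed reduction, then inverted in the oxirane closure.

Key step: step 12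

Numbering and abbreviations: from compound 12 onward the target locants are used (C1 quaternary oxirane carbon, C7 its CH2O arm, C2/C3 acetoxy carbons, C4/C5 carbinols, C6 oxirane CH). The furanoses 1–3 and 7–11 carry sugar locants; sugar C1–C5 = target C6–C2, sugar C6 = target C1, sugar C7 = target C7. NAP = 2-naphthylmethyl.
Remark on the chemistry: the anomeric mixtures 9–11 are carried on unseparated, since the anomeric carbon ends as the C6 aldehyde.

**Step 1**
Reactants: 1 1,2:5,6-di-O-isopropylidene-α-D-glucofuranose (diacetone-D-glucose)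
Product: 2 3-O-benzyl-1,2:5,6-di-O-isopropylidene-α-D-glucofuranose
Conditions: NaH, BnBr, Bu4NI (cat.), DMF, 0 °C → rt
Reagents that add atoms: benzyl bromide BrCc1ccccc1
Why: Williamson etherification of the single free hydroxyl (sugar O3, later O4 of the target) installs a benzyl group that stays to the last step; no stereocentre is involved.

**Step 2**
Reactants: 2 3-O-benzyl-1,2:5,6-di-O-isopropylidene-α-D-glucofuranose
Product: 3 3-O-benzyl-1,2-O-isopropylidene-α-D-xylo-pentodialdo-1,4-furanose
Conditions: H5IO6, EtOAc, rt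
Reagents that add atoms: none
Why: Periodic acid hydrolyses the terminal 5,6-acetonide faster than the ring-fused 1,2-acetonide and cleaves the freed glycol at once (Malaprade glycol cleavage), giving the C5 aldehyde with C2–C4 of glucose untouched.

**Step 3**
Reactants: 4 2-bromoprop-2-en-1-ol
Product: 5 2-bromoallyl 2-naphthylmethyl ether
Conditions: NaH, THF, 0 °C; 2-(bromomethyl)naphthalene, Bu4NI (cat.), 0 °C → rt
Reagents that add atoms: 2-(bromomethyl)naphthalene BrCc1ccc2ccccc2c1
Why: Williamson etherification of the primary allylic alkoxide with a reactive arylmethyl bromide; the vinylic bromide takes no part.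

**Step 4**
Reactants: 5 2-bromoallyl 2-naphthylmethyl ether; 3 3-O-benzyl-1,2-O-isopropylidene-α-D-xylo-pentodialdo-1,4-furanose
Product: 7 3-O-benzyl-6-deoxy-1,2-O-isopropylidene-6-C-methylidene-7-O-(2-naphthylmethyl)-β-L-ido-heptofuranose, via alkenyllithium 6 (not isolated)
Conditions: 5, t-BuLi (2 equiv), Et2O, −78 °C; then 3, −78 °C; aq. NH4Cl
Reagents that add atoms: none
Why: Bromine–lithium exchange and 1,2-addition of the alkenyllithium to the aldehyde; in ether lithium should bridge the formyl and furanose ring oxygens (Cram chelate) so that the nucleophile enters anti to C3 and its benzyloxy group, which gives the 4,5-threo (L-ido) carbinol, the sense usually found for carbanion additions to this aldehyde, and any D-gluco epimer would be removed by chromatography.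

**Step 5**
Reactants: 7 3-O-benzyl-6-deoxy-1,2-O-isopropylidene-6-C-methylidene-7-O-(2-naphthylmethyl)-β-L-ido-heptofuranose
Product: 8 3-O-benzyl-6-deoxy-1,2-O-isopropylidene-6-C-methylidene-5,7-di-O-(2-naphthylmethyl)-β-L-ido-heptofuranose
Conditions: NaH, 2-(bromomethyl)naphthalene, Bu4NI (cat.), DMF, 0 °C → rt
Reagents that add atoms: 2-(bromomethyl)naphthalene BrCc1ccc2ccccc2c1
Why: Williamson etherification of the new carbinol; NAP is chosen because it should survive the two acidic steps that follow and can still be removed by DDQ beside benzyl ethers.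

**Step 6**
Reactants: 8 3-O-benzyl-6-deoxy-1,2-O-isopropylidene-6-C-methylidene-5,7-di-O-(2-naphthylmethyl)-β-L-ido-heptofuranose
Product: 9 methyl 3-O-benzyl-6-deoxy-6-C-methylidene-5,7-di-O-(2-naphthylmethyl)-L-ido-heptofuranoside (α/β mixture, free 2-OH)
Conditions: HCl (1.25 M in MeOH), rt
Reagents that add atoms: methanol CO
Why: Acid-catalysed transacetalisation (Fischer-type glycosidation) replaces the 1,2-acetonide by a methyl furanoside and frees O2; with O5 etherified only a furanoside can form.

**Step 7**
Reactants: 9 methyl 3-O-benzyl-6-deoxy-6-C-methylidene-5,7-di-O-(2-naphthylmethyl)-L-ido-heptofuranoside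
Product: 10 methyl 2,3-di-O-benzyl-6-deoxy-6-C-methylidene-5,7-di-O-(2-naphthylmethyl)-L-ido-heptofuranoside (α/β)
Conditions: NaH, BnBr, Bu4NI (cat.), DMF, 0 °C → rt
Reagents that add atoms: benzyl bromide BrCc1ccccc1
Why: Williamson etherification of the only free hydroxyl completes the 2,3-di-O-benzyl pair that ends as the C4/C5 diol of the target.

**Step 8**
Reactants: 10 methyl 2,3-di-O-benzyl-6-deoxy-6-C-methylidene-5,7-di-O-(2-naphthylmethyl)-L-ido-heptofuranoside
Product: 11 2,3-di-O-benzyl-6-deoxy-6-C-methylidene-5,7-di-O-(2-naphthylmethyl)-L-ido-heptofuranose (lactol, α/β)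
Conditions: 1 M aq. HCl/1,4-dioxane (1:3), 65 °C
Reagents that add atoms: water O
Why: Acid hydrolysis of the furanoside acetal, which is far more labile than the arylmethyl ethers; the 1,1-disubstituted alkene, deactivated by two allylic oxygens, is expected to persist.

**Step 9**
Reactants: 11 2,3-di-O-benzyl-6-deoxy-6-C-methylidene-5,7-di-O-(2-naphthylmethyl)-L-ido-heptofuranose
Product: 12 acyclic L-ido diene carbinol CH2=C6H–C5H(OBn)–C4H(OBn)–C3H(OH)–C2H(ONAP)–C1(=CH2)–C7H2ONAP
Conditions: Ph3PCH3Br, KOtBu, THF, 0 → 45 °C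
Reagents that add atoms: methyltriphenylphosphonium bromide C[P+](c1ccccc1)(c1ccccc1)c1ccccc1.[Br-]
Why: Wittig methylenation of the open-chain aldehyde tautomer of the lactol opens the furanose for good, stores the C6 aldehyde as a vinyl group and frees the former ring oxygen as the C3 hydroxyl.

**Step 10**
Reactants: 12 acyclic L-ido diene carbinol
Product: 13 fully protected diene CH2=C6H–C5H(OBn)–C4H(OBn)–C3H(ONAP)–C2H(ONAP)–C1(=CH2)–C7H2ONAP
Conditions: NaH, 2-(bromomethyl)naphthalene, Bu4NI (cat.), DMF, 0 °C → rt
Reagents that add atoms: 2-(bromomethyl)naphthalene BrCc1ccc2ccccc2c1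
Why: Williamson etherification puts the second NAP group on the O2/O3 pair that later becomes the diacetate.

**Step 11**
Reactants: 13 fully protected diene
Product: 14 2,3-di-O-benzyl-4,5,7-tri-O-(2-naphthylmethyl)-aldehydo-L-ido-heptos-6-ulose (target numbering: C6 aldehyde, C5/C4 OBn, C3/C2 ONAP, C1 ketone, C7H2ONAP)
Conditions: OsO4 (2 mol %), NaIO4, 2,6-lutidine, 1,4-dioxane/H2O (3:1), rt
Reagents that add atoms: osmium tetroxide O=[Os](=O)(=O)=O; sodium periodate [Na+].[O-]I(=O)(=O)=O
Why: Lemieux–Johnson oxidation dihydroxylates the vinyl and the 1,1-disubstituted alkene and cleaves both glycols in the same flask, each losing its CH2 terminus; the lutidine buffer should protect the α-alkoxy centres C2 and C5 from epimerisation, and the naphthalene rings, unlike under ozonolysis, are left alone.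

**Step 12**
Reactants: 14 L-ido keto-aldehyde
Product: 15 α-ketol: cyclohexanone with C6 ketone, tertiary C1–OH (axial, cis to O2) carrying equatorial C7H2ONAP, ONAP at C2 and C3, OBn at C4 and C5 (C2–C5 substituents all-trans, all equatorial)
Conditions: 2-(pentafluorophenyl)-6,7-dihydro-5H-pyrrolo[2,1-c][1,2,4]triazol-2-ium tetrafluoroborate (15 mol %), i-Pr2NEt (15 mol %), toluene (0.02 M), rt
Reagents that add atoms: none
Why: The triazolylidene released by the amine adds to the C6 aldehyde (the ketone cannot give the enaminol), proton transfer gives the nucleophilic enaminol, and this acyl-anion equivalent attacks the C1 ketone before the carbene is expelled, leaving the C6 ketone and the tertiary C1 carbinol. The closest known reaction type is the carbene-catalysed intramolecular crossed aldehyde–ketone benzoin cyclisation, which has been applied to polyalkoxylated, sugar-derived dicarbonyls. The cyclohexane closes in a 6-exo-trig mode through a chair in which the four alkoxy groups at C2–C5 are equatorial, so the C2–O and C5–O bonds lie anti to the forming C1–C6 bond. The one new stereocentre, C1, should be set by this chair: the ketone keeps its larger CH2ONAP arm equatorial (Felkin–Anh sense with respect to C2), so the carbonyl oxygen, within hydrogen-bonding reach of the enaminol OH, becomes the axial hydroxyl cis to O2. The step needs the aldehyde as sole donor and the ketone as acceptor without homo-benzoin, and it must spare the base-labile α- and β-alkoxy carbonyls; the aldehyde/ketone difference, the six-atom tether at high dilution, ether-only protection and an acidic N-pentafluorophenyl triazolium paired with a weak amine base are what should secure this.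

**Step 13**
Reactants: 15 α-ketol
Product: 16 trans-1,6-diol (C6–OH axial, anti to the axial C1–OH; otherwise as 15)
Conditions: Me4NBH(OAc)3, MeCN/AcOH (1:1), −30 → 0 °C
Reagents that add atoms: none
Why: Saksena–Evans hydroxyl-directed reduction: the tertiary C1–OH exchanges onto boron and hydride is delivered within the molecule to the face of the C6 ketone that this axial hydroxyl occupies, so the new C6–OH should be axial and trans to O1, as the oxirane closure requires.

**Step 14**
Reactants: 16 trans-1,6-diol
Product: 18 1,6-epoxide with oxirane oxygen cis to O2 and trans to O5 (ONAP at C2 C3 C7 and OBn at C4 C5), via C6 mesylate 17 (not isolated)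
Conditions: MsCl, Et3N, CH2Cl2, 0 °C; then MeOH, K2CO3, rt
Reagents that add atoms: none
Why: Sulfonylation touches only the secondary C6–OH, and the tertiary C1 alkoxide then displaces the trans-diaxial mesylate in an intramolecular Williamson (3-exo-tet) closure with inversion at C6, placing the oxirane oxygen on the face of the former C1–OH.

**Step 15**
Reactants: 18 1,6-epoxide tris-NAP ether
Product: 19 epoxy triol (free C2–OH, C3–OH and C7–OH; 4,5-di-O-benzyl)
Conditions: DDQ, CH2Cl2/pH 7 phosphate buffer (9:1), 0 °C → rt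
Reagents that add atoms: none
Why: Oxidative cleavage of the three 2-naphthylmethyl ethers by DDQ (hydride abstraction, then hydrolysis of the oxocarbenium ions) is selective over benzyl ethers, and the buffered wet medium should spare the oxirane and suppress arylidene acetal formation.

**Step 16**
Reactants: 19 epoxy triol
Product: 21 4,5-di-O-benzyl ether of the target (C7 benzoate and C2 C3 diacetate), via C7 monobenzoate 20 (not isolated)
Conditions: BzCl (1.05 equiv), pyridine, CH2Cl2, −40 → 0 °C; then Ac2O, DMAP (cat.), rt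
Reagents that add atoms: benzoyl chloride O=C(Cl)c1ccccc1; acetic anhydride CC(=O)OC(C)=O
Why: Rate-selective acylation: at low temperature the primary C7–OH should be benzoylated ahead of the two flanked secondary hydroxyls, which are then acetylated in the same flask under conditions too weakly basic for epoxide migration.

**Step 17**
Reactants: 21 4,5-di-O-benzyl ether of the target
Product: 22 target: 7-O-benzoyl-2,3-di-O-acetyl-1,6-epoxide with free C4–OH and C5–OH (oxirane oxygen, O2 and O4 on one face; C7, O3 and O5 on the other)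
Conditions: H2 (1 atm), Pd(OH)2/C, EtOAc, rt
Reagents that add atoms: none
Why: Catalytic hydrogenolysis of the two benzyl ethers under neutral conditions, which should leave the non-benzylic oxirane and the three esters untouched.

**Compound list**
1 | 1,2:5,6-di-O-isopropylidene-α-D-glucofuranose | O[C@@H]1[C@H]2OC(C)(C)O[C@H]2O[C@@H]1[C@H]1COC(C)(C)O1 | starting material
2 | 3-O-benzyl-1,2:5,6-di-O-isopropylidene-α-D-glucofuranose | c1ccccc1CO[C@@H]1[C@H]2OC(C)(C)O[C@H]2O[C@@H]1[C@H]1COC(C)(C)O1 | intermediate
3 | 3-O-benzyl-1,2-O-isopropylidene-α-D-xylo-pentodialdo-1,4-furanose | c1ccccc1CO[C@@H]1[C@H]2OC(C)(C)O[C@H]2O[C@@H]1C=O | intermediate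
4 | 2-bromoprop-2-en-1-ol | OCC(Br)=C | starting material
5 | 2-bromoallyl 2-naphthylmethyl ether | C=C(Br)COCc1ccc2ccccc2c1 | intermediate
6 | {3-[(2-naphthyl)methoxy]prop-1-en-2-yl}lithium | [Li]C(=C)COCc1ccc2ccccc2c1 | intermediate (not isolated)
7 | 3-O-benzyl-6-deoxy-1,2-O-isopropylidene-6-C-methylidene-7-O-(2-naphthylmethyl)-β-L-ido-heptofuranose | c1ccccc1CO[C@@H]1[C@H]2OC(C)(C)O[C@H]2O[C@@H]1[C@@H](O)C(=C)COCc1ccc2ccccc2c1 | intermediate
8 | 3-O-benzyl-6-deoxy-1,2-O-isopropylidene-6-C-methylidene-5,7-di-O-(2-naphthylmethyl)-β-L-ido-heptofuranose | c1ccccc1CO[C@@H]1[C@H]2OC(C)(C)O[C@H]2O[C@@H]1[C@@H](OCc1ccc2ccccc2c1)C(=C)COCc1ccc2ccccc2c1 | intermediate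
9 | methyl 3-O-benzyl-6-deoxy-6-C-methylidene-5,7-di-O-(2-naphthylmethyl)-L-ido-heptofuranoside (α/β) | c1ccccc1CO[C@@H]1[C@@H](O)C(OC)O[C@@H]1[C@@H](OCc1ccc2ccccc2c1)C(=C)COCc1ccc2ccccc2c1 | intermediate
10 | methyl 2,3-di-O-benzyl-6-deoxy-6-C-methylidene-5,7-di-O-(2-naphthylmethyl)-L-ido-heptofuranoside (α/β) | c1ccccc1CO[C@@H]1[C@@H](OCc2ccccc2)C(OC)O[C@@H]1[C@@H](OCc1ccc2ccccc2c1)C(=C)COCc1ccc2ccccc2c1 | intermediate
11 | 2,3-di-O-benzyl-6-deoxy-6-C-methylidene-5,7-di-O-(2-naphthylmethyl)-L-ido-heptofuranose (α/β) | c1ccccc1CO[C@@H]1[C@@H](OCc2ccccc2)C(O)O[C@@H]1[C@@H](OCc1ccc2ccccc2c1)C(=C)COCc1ccc2ccccc2c1 | intermediate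
12 | acyclic L-ido diene carbinol (free C3–OH) | C=C[C@H](OCc1ccccc1)[C@@H](OCc1ccccc1)[C@H](O)[C@@H](OCc1ccc2ccccc2c1)C(=C)COCc1ccc2ccccc2c1 | intermediate
13 | fully protected acyclic L-ido diene | C=C[C@H](OCc1ccccc1)[C@@H](OCc1ccccc1)[C@H](OCc1ccc2ccccc2c1)[C@@H](OCc1ccc2ccccc2c1)C(=C)COCc1ccc2ccccc2c1 | intermediate
14 | 2,3-di-O-benzyl-4,5,7-tri-O-(2-naphthylmethyl)-aldehydo-L-ido-heptos-6-ulose | O=C[C@H](OCc1ccccc1)[C@@H](OCc1ccccc1)[C@H](OCc1ccc2ccccc2c1)[C@@H](OCc1ccc2ccccc2c1)C(=O)COCc1ccc2ccccc2c1 | intermediate
15 | α-ketol (C6 ketone, axial tertiary C1–OH, equatorial C7H2ONAP) | O=C1[C@H](OCc2ccccc2)[C@@H](OCc2ccccc2)[C@H](OCc2ccc3ccccc3c2)[C@@H](OCc2ccc3ccccc3c2)[C@]1(O)COCc1ccc2ccccc2c1 | intermediate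
16 | trans-1,6-diol (C6–OH axial) | O[C@@H]1[C@H](OCc2ccccc2)[C@@H](OCc2ccccc2)[C@H](OCc2ccc3ccccc3c2)[C@@H](OCc2ccc3ccccc3c2)[C@]1(O)COCc1ccc2ccccc2c1 | intermediate
17 | C6 mesylate of 16 | CS(=O)(=O)O[C@@H]1[C@H](OCc2ccccc2)[C@@H](OCc2ccccc2)[C@H](OCc2ccc3ccccc3c2)[C@@H](OCc2ccc3ccccc3c2)[C@]1(O)COCc1ccc2ccccc2c1 | intermediate (not isolated)
18 | 1,6-epoxide, 2,3,7-tri-O-NAP, 4,5-di-O-Bn | c1ccc2cc(ccc2c1)CO[C@H]1[C@H](OCc2ccccc2)[C@@H](OCc2ccccc2)[C@@H]2O[C@]2(COCc2ccc3ccccc3c2)[C@@H]1OCc1ccc2ccccc2c1 | intermediate
19 | epoxy triol, 4,5-di-O-Bn | O[C@H]1[C@H](OCc2ccccc2)[C@@H](OCc2ccccc2)[C@@H]2O[C@]2(CO)[C@@H]1O | intermediate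
20 | C7 monobenzoate of 19 | O[C@H]1[C@H](OCc2ccccc2)[C@@H](OCc2ccccc2)[C@@H]2O[C@]2(COC(=O)c2ccccc2)[C@@H]1O | intermediate (not isolated)
21 | 4,5-di-O-benzyl ether of the target | CC(=O)O[C@H]1[C@H](OCc2ccccc2)[C@@H](OCc2ccccc2)[C@@H]2O[C@]2(COC(=O)c2ccccc2)[C@@H]1OC(C)=O | intermediate
22 | target (CNP0171674.1) | CC(=O)O[C@H]1[C@H](O)[C@@H](O)[C@@H]2O[C@]2(COC(=O)c2ccccc2)[C@@H]1OC(C)=O | target

**Step count and risks**
Total: 17 steps. Longest linear sequence: 16 steps (1 → 22 through steps 1, 2 and 4–17); step 3 is a one-step side branch.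

Step 12 (ring closure). What may go wrong: base-induced β-elimination of an arylmethanol from the α,β-dialkoxy carbonyls, epimerisation next to the carbonyls, or attack on the wrong face of the ketone. A chiral aminoindanol-derived triazolium would be the first adjustment within the same reaction. The fallback changes the bond-forming event to a reductive coupling and sets out from 14. SmI2 with t-BuOH in THF at −78 °C should couple the aldehyde and ketone ketyls to the cis-1,6-diol F1, with the CH2ONAP arm again equatorial and the C6 oxygen trans to O5. Swern oxidation of its secondary carbinol then comes back to the route at 15.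

Step 4 (chain union). What may go wrong: poor facial selectivity in the addition to the aldehyde, giving much of the D-gluco carbinol.

Step 13 (C6 configuration). What may go wrong: slow exchange of the hindered tertiary hydroxyl onto boron, so that hydride attacks intermolecularly from the opposite face. The fallback accepts that face and sets out from 15. NaBH4 in MeOH, attacking anti to the axial C1–OH, should give the cis-1,6-diol F1. Trimethyl orthoacetate with PPTS converts it into the cyclic orthoacetate F2. AcBr in CH2Cl2 opens the derived acetoxonium ion with bromide at C6 with inversion, giving the trans bromo acetate F3. K2CO3 in MeOH removes the acetate and lets the C1 alkoxide displace bromide. The double inversion at C6 puts the oxirane oxygen on the face of the cis-diol, and the sequence comes back at 18.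

**Further compounds**
F1 | step 12 | cis-1,6-diol (C6 epimer of 16; C1–OH and C6–OH both cis to O2) | O[C@H]1[C@H](OCc2ccccc2)[C@@H](OCc2ccccc2)[C@H](OCc2ccc3ccccc3c2)[C@@H](OCc2ccc3ccccc3c2)[C@]1(O)COCc1ccc2ccccc2c1
F2 | step 13 | cyclic 1,6-orthoacetate (2-methoxy-2-methyl-1,3-dioxolane) of F1 | COC1(C)O[C@H]2[C@H](OCc3ccccc3)[C@@H](OCc3ccccc3)[C@H](OCc3ccc4ccccc4c3)[C@@H](OCc3ccc4ccccc4c3)[C@]2(O1)COCc1ccc2ccccc2c1
F3 | step 13 | trans bromo acetate (C6–Br axial, C1–OAc) | Br[C@@H]1[C@H](OCc2ccccc2)[C@@H](OCc2ccccc2)[C@H](OCc2ccc3ccccc3c2)[C@@H](OCc2ccc3ccccc3c2)[C@]1(OC(C)=O)COCc1ccc2ccccc2c1
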